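**Retrosynthetic overview**

- Target 18 ← C2 sulfenylation of the 3-(methylsulfanyl)indole 17 ← N-detosylation of 16 ← aromatising thioenol-ether formation at the C3 ketone of indolin-3-one 14.
- 14 ← aryne annulation that makes N1–C7a and C3–C3a in one operation from silyl triflate 9 (through aryne 13) and ethyl N-tosylglycinate 12. The five-membered ring is the only ring formed; the benzene ring is carried in intact.
- Feature the plan rests on: on the benzene ring, N1 (on C7a) and C3 (on C3a) are ortho neighbours, with C7–H beside C7a and the C4 bromine beside C3a, followed by C5–Br and C6–Br. This is the substitution pattern of 3,4,5-tribromobenzyne, whose bromine next to the triple bond decides where nitrogen adds.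
- 9 ← 3,4,5-tribromophenol 3 (from aniline 1) by carbamate-directed ortho-silylation, carbamate removal and triflation; 12 ← glycine ethyl ester hydrochloride 10 + tosyl chloride 11.

Key step: step 6

Assumption: intermediate 5 is drawn as the N-silyl carbamate; if silicon sits on the carbonyl oxygen instead (silyl imidate), the metalation and the acidic work-up should proceed in the same way.

**Route**

Step 1
Reactants: 1 3,4,5-tribromoaniline
Product: 3 3,4,5-tribromophenol, via diazonium hydrogensulfate 2 (not isolated)
Conditions: NaNO2, conc. H2SO4, AcOH, 0–10 °C; then 40% aq. H2SO4, 110 °C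
Reagents that add atoms: water, O (sodium nitrite, [Na+].[O-]N=O, supplies only the outer nitrogen of intermediate 2, which leaves as N2)
Why: Diazotisation of the weakly basic aniline with nitrosylsulfuric acid followed by thermal hydrolysis of the diazonium salt exchanges NH2 for OH without touching the C–Br bonds, and the symmetric ring allows only one phenol.

Step 2
Reactants: 3 3,4,5-tribromophenol
Product: 4 3,4,5-tribromophenyl N-isopropylcarbamate
Conditions: iPrNCO, Et3N (cat.), CH2Cl2, rt
Reagents that add atoms: isopropyl isocyanate, CC(C)N=C=O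
Why: Amine-catalysed addition of the phenol O–H across the isocyanate (carbamoylation) installs an ortho-directing group that can later be removed by mild E1cB fragmentation.

Step 3
Reactants: 4 3,4,5-tribromophenyl N-isopropylcarbamate
Product: 7 3,4,5-tribromo-2-(trimethylsilyl)phenyl N-isopropylcarbamate, via N-silyl carbamate 5 (not isolated), via C-silylated N-silyl carbamate 6 (not isolated)
Conditions: TBSOTf, TMEDA, Et2O, 0 °C → rt; then Me3SiCl, LiN(iPr)2 (LDA, 2.2 equiv), THF, −78 °C; aq. NaHSO4, rt
Reagents that add atoms: chlorotrimethylsilane, C[Si](C)(C)Cl (tert-butyldimethylsilyl triflate, CC(C)(C)[Si](C)(C)OS(=O)(=O)C(F)(F)F, puts silicon only on intermediates 5 and 6)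
Why: Directed ortho-metalation with in situ silyl quench: once the N–H is masked, the amide base removes the proton flanked by the carbamate oxygen and the C3 bromine (both ortho sites are equivalent), and the aryllithium is silylated at once by the Me3SiCl already present, which should forestall LiBr loss, halogen dance and anionic Fries shift, while an amide base avoids the bromine–lithium exchange an alkyllithium would cause.

Step 4
Reactants: 7 3,4,5-tribromo-2-(trimethylsilyl)phenyl N-isopropylcarbamate
Product: 9 3,4,5-tribromo-2-(trimethylsilyl)phenyl trifluoromethanesulfonate, via silylphenol 8 (not isolated)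
Conditions: DBU, Et2NH, MeCN, 40 °C; then PhNTf2, rt
Reagents that add atoms: N-phenylbis(trifluoromethanesulfonimide), O=S(=O)(N(c1ccccc1)S(=O)(=O)C(F)(F)F)C(F)(F)F
Why: DBU deprotonates the carbamate N–H, the phenoxide is expelled (E1cB) with diethylamine trapping the isocyanate as a urea, and the phenoxide is triflated in the same flask, a non-nucleophilic sequence that should leave the crowded C–Si bond intact.

Step 5
Reactants: 10 glycine ethyl ester hydrochloride; 11 p-toluenesulfonyl chloride
Product: 12 ethyl N-(4-methylbenzenesulfonyl)glycinate (ethyl N-tosylglycinate)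
Conditions: Et3N (2.2 equiv), CH2Cl2, 0 °C → rt
Reagents that add atoms: none
Why: N-Sulfonylation of the liberated primary amine gives the acidic sulfonamide N–H required for addition to the aryne.

Step 6
Reactants: 9 3,4,5-tribromo-2-(trimethylsilyl)phenyl trifluoromethanesulfonate; 12 ethyl N-tosylglycinate
Product: 14 4,5,6-tribromo-1-tosylindolin-3-one, via 3,4,5-tribromobenzyne 13 (not isolated)
Conditions: CsF (3 equiv), MeCN, rt, slow addition of 9 to 12 (1.3 equiv)
Reagents that add atoms: none
Why: Fluoride attacks silicon of 9 and triflate departs to give aryne 13; the caesium sulfonamide of 12 adds through nitrogen, and the aryl anion so formed attacks the ester carbonyl and expels ethoxide, a formal (3+2) annulation by insertion of the aryne into the N–H/CO2Et pair. The closest known reaction type is the annulation of arynes from ortho-silylaryl triflates with N-sulfonyl α-amino esters to N-sulfonylindolin-3-ones, taken together with the distortion-controlled regioselectivity of additions to 3-haloarynes. The single ring formed, N1–C2–C3–C3a–C7a, closes by 5-exo-trig attack of the C3a carbanion on the ester carbon, the N1–C7a bond being made first and the C3–C3a bond second. No stereocentre is created. The step needs nitrogen to add to the aryne carbon remote from bromine: the C–Br bond beside the triple bond widens the internal angle at the distal carbon, making it the more electrophilic terminus, and stabilises negative charge on the proximal carbon inductively, so nitrogen should go to the future C7a and the anion should sit at the future C3a next to C4–Br. It also needs acylation to outrun bromide loss or protonation of the ortho-bromoaryl anion, which the ester held two atoms from nitrogen is placed to secure, and fluoride in MeCN at room temperature should leave all three C–Br bonds alone.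

Step 7
Reactants: 14 4,5,6-tribromo-1-tosylindolin-3-one
Product: 16 4,5,6-tribromo-3-(methylsulfanyl)-1-tosyl-1H-indole, via dithioketal 15 (not isolated)
Conditions: MeSSiMe3 (2.5 equiv), TMSOTf (cat.), CH2Cl2, 0 → 40 °C
Reagents that add atoms: (methylsulfanyl)trimethylsilane, CS[Si](C)(C)C
Why: Lewis-acid thioketalisation of the ketone by the thiosilane, then loss of methanethiol through the C3 thionium ion and C2 deprotonation (thioenol ether formation), should be driven to the vinyl sulfide by aromatisation of the five-membered ring to the indole, with the N-sulfonyl group and aryl bromides inert.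

Step 8
Reactants: 16 4,5,6-tribromo-3-(methylsulfanyl)-1-tosyl-1H-indole
Product: 17 4,5,6-tribromo-3-(methylsulfanyl)-1H-indole
Conditions: Cs2CO3, THF/MeOH (2:1), rt → 50 °C
Reagents that add atoms: none
Why: Methoxide attacks sulfur of the N-sulfonylindole and releases the electron-poor indolide (nucleophilic N-desulfonylation), under conditions that spare aryl bromides and the thioether, unlike dissolving-metal detosylation.

Step 9
Reactants: 17 4,5,6-tribromo-3-(methylsulfanyl)-1H-indole
Product: 18 4,5,6-tribromo-2,3-bis(methylsulfanyl)-1H-indole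
Conditions: MeSSMe, SO2Cl2, CH2Cl2, −20 °C; then 17, −20 °C → rt
Reagents that add atoms: dimethyl disulfide, CSSC (converted in the flask by SO2Cl2 into methanesulfenyl chloride, CSCl)
Why: Electrophilic sulfenylation of a 3-sulfanylindole by a sulfenyl chloride should place the second sulfur on C2, the only open carbon of the pyrrole ring, either directly or through a 3,3-bis(sulfanyl)-3H-indolium ion followed by 1,2-sulfur shift and proton loss.

**Compound list**

1 | 3,4,5-tribromoaniline | Nc1cc(Br)c(Br)c(Br)c1 | starting material
2 | 3,4,5-tribromobenzenediazonium hydrogensulfate | N#[N+]c1cc(Br)c(Br)c(Br)c1.OS(=O)(=O)[O-] | intermediate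
3 | 3,4,5-tribromophenol | Oc1cc(Br)c(Br)c(Br)c1 | intermediate
4 | 3,4,5-tribromophenyl N-isopropylcarbamate | CC(C)NC(=O)Oc1cc(Br)c(Br)c(Br)c1 | intermediate
5 | 3,4,5-tribromophenyl N-(tert-butyldimethylsilyl)-N-isopropylcarbamate | CC(C)N(C(=O)Oc1cc(Br)c(Br)c(Br)c1)[Si](C)(C)C(C)(C)C | intermediate
6 | 3,4,5-tribromo-2-(trimethylsilyl)phenyl N-(tert-butyldimethylsilyl)-N-isopropylcarbamate | CC(C)N(C(=O)Oc1cc(Br)c(Br)c(Br)c1[Si](C)(C)C)[Si](C)(C)C(C)(C)C | intermediate
7 | 3,4,5-tribromo-2-(trimethylsilyl)phenyl N-isopropylcarbamate | CC(C)NC(=O)Oc1cc(Br)c(Br)c(Br)c1[Si](C)(C)C | intermediate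
8 | 3,4,5-tribromo-2-(trimethylsilyl)phenol (present as its amidinium phenoxide) | C[Si](C)(C)c1c(O)cc(Br)c(Br)c1Br | intermediate
9 | 3,4,5-tribromo-2-(trimethylsilyl)phenyl trifluoromethanesulfonate | C[Si](C)(C)c1c(OS(=O)(=O)C(F)(F)F)cc(Br)c(Br)c1Br | intermediate
10 | glycine ethyl ester hydrochloride | Cl.NCC(=O)OCC | starting material
11 | p-toluenesulfonyl chloride | Cc1ccc(cc1)S(=O)(=O)Cl | starting material
12 | ethyl N-(4-methylbenzenesulfonyl)glycinate | CCOC(=O)CNS(=O)(=O)c1ccc(C)cc1 | intermediate
13 | 3,4,5-tribromobenzyne (3,4,5-tribromo-1,2-didehydrobenzene) | BrC1=C(Br)C(Br)=CC#C1 | intermediate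
14 | 4,5,6-tribromo-1-(4-methylbenzenesulfonyl)indolin-3-one | Cc1ccc(cc1)S(=O)(=O)N1CC(=O)c2c1cc(Br)c(Br)c2Br | intermediate
15 | 4,5,6-tribromo-3,3-bis(methylsulfanyl)-1-(4-methylbenzenesulfonyl)indoline | CSC1(SC)CN(S(=O)(=O)c2ccc(C)cc2)c2cc(Br)c(Br)c(Br)c21 | intermediate
16 | 4,5,6-tribromo-3-(methylsulfanyl)-1-(4-methylbenzenesulfonyl)-1H-indole | CSc1cn(S(=O)(=O)c2ccc(C)cc2)c2cc(Br)c(Br)c(Br)c12 | intermediate
17 | 4,5,6-tribromo-3-(methylsulfanyl)-1H-indole | CSc1c[nH]c2cc(Br)c(Br)c(Br)c12 | intermediate
18 | 4,5,6-tribromo-2,3-bis(methylsulfanyl)-1H-indole | CSc1[nH]c2cc(Br)c(Br)c(Br)c2c1SC | target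

**Step count**

Total step count: 9. Longest linear sequence: 8 steps (steps 1, 2, 3, 4, 6, 7, 8, 9, from 1 to 18); step 5 is a one-step branch.

**Steps most likely to fail**

1. Step 6. The ortho-bromoaryl anion may lose bromide or be protonated before it acylates, which would give open-chain N-aryl glycinate or products of a second aryne. The acidic indolinone may also be arylated by further aryne. Fallback without an aryne, setting out from 1 and returning at 14: 1 is sulfonylated with 11 in pyridine to N-(3,4,5-tribromophenyl)-4-methylbenzenesulfonamide F1, and alkylated with ethyl bromoacetate and K2CO3 in DMF to ethyl N-(3,4,5-tribromophenyl)-N-tosylglycinate F2. Saponification with LiOH in THF/water gives N-(3,4,5-tribromophenyl)-N-tosylglycine F3, and SOCl2 gives N-(3,4,5-tribromophenyl)-N-tosylglycyl chloride F4. Intramolecular Friedel–Crafts acylation with AlCl3 in 1,2-dichloroethane then closes C3–C3a. The two ortho positions of the symmetric ring are equivalent, so only 14 can result.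

2. Step 3. Bromine migration between lithiated and unlithiated arene, LiBr elimination from the ortho-bromoaryllithium, or a second silylation at the equivalent ortho site may erode the metalation. Fallback by halogen–lithium exchange instead of deprotonation, setting out from 3 and returning at 9: 3 is mono-iodinated ortho to the hydroxyl (N-iodosuccinimide, cat. TsOH, MeCN) to 3,4,5-tribromo-2-iodophenol F5, and O-silylated with hexamethyldisilazane to (3,4,5-tribromo-2-iodophenoxy)trimethylsilane F6. Treatment with n-BuLi in THF at −100 °C should exchange iodine faster than bromine and trigger 1,3 O→C silyl migration (retro-Brook) to the lithium salt of 8, which Tf2O converts in the same flask into 9.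

3. Step 7. Condensation at the peri-hindered, deactivated ketone may be incomplete, or the substrate may rest as its O-silyl enol instead of exchanging oxygen for sulfur. Fallback that removes the ketone oxygen and brings sulfur in electrophilically, setting out from 14 and returning at 17: NaBH4 in THF/MeOH reduces 14 to racemic 4,5,6-tribromo-1-tosylindolin-3-ol F7, and TsOH in warm toluene dehydrates it to 4,5,6-tribromo-1-tosyl-1H-indole F8. Cs2CO3 in THF/MeOH removes the sulfonyl group to give 4,5,6-tribromo-1H-indole F9. One equivalent of methanesulfenyl chloride in CH2Cl2 at −78 °C should then sulfenylate C3, the most nucleophilic position, to give 17.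

**Further compounds**

F1 | step 6 | N-(3,4,5-tribromophenyl)-4-methylbenzenesulfonamide | Cc1ccc(cc1)S(=O)(=O)Nc1cc(Br)c(Br)c(Br)c1
F2 | step 6 | ethyl N-(3,4,5-tribromophenyl)-N-(4-methylbenzenesulfonyl)glycinate | CCOC(=O)CN(c1cc(Br)c(Br)c(Br)c1)S(=O)(=O)c1ccc(C)cc1
F3 | step 6 | N-(3,4,5-tribromophenyl)-N-(4-methylbenzenesulfonyl)glycine | OC(=O)CN(c1cc(Br)c(Br)c(Br)c1)S(=O)(=O)c1ccc(C)cc1
F4 | step 6 | N-(3,4,5-tribromophenyl)-N-(4-methylbenzenesulfonyl)glycyl chloride | ClC(=O)CN(c1cc(Br)c(Br)c(Br)c1)S(=O)(=O)c1ccc(C)cc1
F5 | step 3 | 3,4,5-tribromo-2-iodophenol | Oc1cc(Br)c(Br)c(Br)c1I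
F6 | step 3 | (3,4,5-tribromo-2-iodophenoxy)trimethylsilane | C[Si](C)(C)Oc1cc(Br)c(Br)c(Br)c1I
F7 | step 7 | rac-4,5,6-tribromo-1-(4-methylbenzenesulfonyl)indolin-3-ol | OC1CN(S(=O)(=O)c2ccc(C)cc2)c2cc(Br)c(Br)c(Br)c12
F8 | step 7 | 4,5,6-tribromo-1-(4-methylbenzenesulfonyl)-1H-indole | Cc1ccc(cc1)S(=O)(=O)n1ccc2c(Br)c(Br)c(Br)cc21
F9 | step 7 | 4,5,6-tribromo-1H-indole | Brc1cc2[nH]ccc2c(Br)c1Br
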